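This flask cannot be read off any earlier run: grey has its equivalents at another strength of solid substrate, while blue and amber have its strength at other equivalents.

| flask | solid substrate | partner | remark | time |
|---|---|---|---|---|
| blue | 0.30 M | 1.2 equiv | run made earlier |  |
| amber | 0.30 M | 2.7 equiv | run made earlier |  |
| grey | 0.45 M | 1.8 equiv | run made earlier |  |
| flask | 0.30 M | 1.80 equiv |  | 5.0 h |

| run | time / h | target / % | solid substrate / % |
|---|---|---|---|
| blue | 1.33 | 1.0 | 81.1 |
| blue | 1.50 | 2.6 | 79.3 |
| blue | 2.00 | 3.1 | 75.2 |
| blue | 3.00 | 5.0 | 68.5 |
| blue | 4.00 | 8.8 | 61.8 |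
| amber | 1.33 | 3.5 | 80.7 |
| amber | 1.50 | 4.3 | 79.3 |
| amber | 2.00 | 6.5 | 74.5 |
| amber | 3.00 | 12.5 | 65.2 |
| amber | 4.00 | 16.9 | 58.3 |
| grey | 1.33 | 2.0 | 87.3 |
| grey | 1.50 | 2.5 | 85.0 |
| grey | 2.00 | 4.4 | 82.4 |
| grey | 3.00 | 8.4 | 76.4 |
| grey | 4.00 | 11.9 | 71.2 |

(standard deviation of a reading: 0.5 percentage points)

- the best time, 5.0 h at the latest, for target
- the amount of target, in percent of the solid substrate charged, at that time

- at the start none of the solid substrate is in solution
- a reading or a percentage of target counts all its forms, free or not

So I start from the plainest case, in which a given amount of partner has the same chance of becoming target in each flask. I divide target, in percent of the solid substrate charged, by the equivalents of partner, which gives the percent of charged partner that has become target. At 4.00 h this reads 7.33% in blue, 6.26% in amber and 6.61% in grey.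

My doubt is that these are not equal: blue stands above amber by 1.1 percentage points. But c(partner) is 0.810 M in both amber and grey, and their values differ by 0.35 points despite different solid charges. This flask's c(partner), 0.540 M, lies above blue's and below amber's, so I take the mean, 6.73%.

The next doubt is that the readings stop before the time limit. From 2.00 h to 4.00 h the mean gain in this percent of charged partner is 4.26%. Adding half of that for the last hour gives the partner share at the limit, the percent of charged partner become target by 5.0 h: 8.86%.

Could target turn down earlier? In amber it still climbs from 12.5% to 16.9% with 58.3% of the solid substrate undissolved, so I take the latest time. Multiplied by 1.80 equiv, the share gives 15.9%.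

The forecast says 16%, between 14% and 18%, at 5 h, holding that “the rate depends on partner concentration, not on the amount of solid”.

The flask gives 16.4% at 5.00 h, with 54.9% of the solid substrate still undissolved.

    solid substrate ⇌ dissolved substrate, rate k1*(cs1 - [dissolved substrate]) while solid is left; crystals form when [dissolved substrate] > cs1 (solubility = 0.120 M, k = 0.460 h⁻¹)
    dissolved substrate + partner ⇌ target (K = 9.30 M⁻¹, k = 0.370 M⁻¹ h⁻¹)
    solid product ⇌ target, rate k3*(cs3 - [target]) while solid is left; crystals form when [target] > cs3 (solubility = 0.0560 M, k = 16.0 h⁻¹)
    partner → decomposed reagent (k = 0.0280 h⁻¹)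

Its partner share is 9.11%, beside my 8.86%. A neighbouring flask, alike but with 4.50 equiv of partner, would hold 39.9% at my share. It holds 33.3% of target, solid product counted in, a partner share of 7.40%.

The numbers in the tables were generated by integration on assumed constants.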